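## Retrosynthetic overview

1. Target ⇒ tri-O-benzyl ether: one final hydrogenolysis frees C9–OH and the glyceryl diol.
2. C7–C8 (key bond) ⇒ ring A aryl iodide + (R)-α-aryloxy aldehyde, joined by an electrochemical Cr/Ni-catalysed aryl addition; C7 is set by 1,2-induction from C8 (Felkin–Anh, erythro).
3. C8–O–C4′ ⇒ SN2 inversion of an (S)-glycerate α-triflate by the phenoxide of dihydrosinapyl alcohol; C8 is bought as O-benzyl-L-serine (diazotisation with retention, then esterification).
4. Ring A glyceryl ether ⇒ Mitsunobu reaction of 4-iodo-2-methoxyphenol with 1,3-bis(benzyloxy)propan-2-ol.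
5. No ring is formed: both benzene rings are bought intact; ring A is attached at C7, ring B at O–C8.

Assumption: neolignan numbering is used (C7 benzylic carbinol, C8 ether carbon, C9 hydroxymethyl, primed locants on ring B); the target is the erythro (7S,8R) isomer, and dihydrosinapyl alcohol is taken as a catalogue compound.

## Route

Step 1
Reactants: 1 4-iodo-2-methoxyphenol; 2 1,3-bis(benzyloxy)propan-2-ol
Product: 3 1-{[1,3-bis(benzyloxy)propan-2-yl]oxy}-4-iodo-2-methoxybenzene
Conditions: PPh3 (1.3 equiv), DIAD (1.3 equiv), THF, 0 °C → 40 °C, 16 h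
Reagents that add atoms: none
Why: Mitsunobu etherification of an acidic phenol with a secondary alcohol; the carbinol carbon carries two identical CH2OBn arms, so no stereocentre arises.

Step 2
Reactants: 4 O-benzyl-L-serine
Product: 7 (S)-3-(benzyloxy)-2-hydroxypropanoic acid, via diazonium carboxylate 5 (not isolated), via alpha-lactone 6 (not isolated)
Conditions: NaNO2 (2 equiv), 1 M aq. H2SO4, 0 °C → rt, 16 h
Reagents that add atoms: water, O
Why: Diazotisation of an α-amino acid; the carboxylate expels N2 with inversion to the α-lactone, which water opens at C2 with a second inversion, so the (S) centre of L-serine is retained.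

Step 3
Reactants: 7 (S)-3-(benzyloxy)-2-hydroxypropanoic acid
Product: 8 methyl (S)-3-(benzyloxy)-2-hydroxypropanoate
Conditions: MeOH, H2SO4 (5 mol %), 50 °C, 6 h
Reagents that add atoms: methanol, CO
Why: Fischer esterification in excess methanol; the stereocentre is not involved and the benzyl ether is stable.

Step 4
Reactants: 8 methyl (S)-3-(benzyloxy)-2-hydroxypropanoate; 9 4-(3-hydroxypropyl)-2,6-dimethoxyphenol (dihydrosinapyl alcohol)
Product: 11 methyl (R)-3-(benzyloxy)-2-[4-(3-hydroxypropyl)-2,6-dimethoxyphenoxy]propanoate, via alpha-triflate 10 (not isolated)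
Conditions: Tf2O (1.0 equiv), 2,6-lutidine (1.1 equiv), CH2Cl2, −78 → −30 °C, 30 min; then 9 (1.2 equiv), K2CO3 (3 equiv), MeCN, −30 °C → rt
Reagents that add atoms: none
Why: SN2 displacement of an α-triflyloxy ester by a phenoxide with Walden inversion turns (S) into (R) at C8; K2CO3 deprotonates only the phenol, so the primary alcohol of 9 stays free.

Step 5
Reactants: 11 methyl (R)-3-(benzyloxy)-2-[4-(3-hydroxypropyl)-2,6-dimethoxyphenoxy]propanoate
Product: 12 (R)-3-(benzyloxy)-2-[4-(3-hydroxypropyl)-2,6-dimethoxyphenoxy]propanal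
Conditions: i-Bu2AlH (2.3 equiv), CH2Cl2, −78 °C, 1 h; MeOH quench at −78 °C, aq. potassium sodium tartrate; crude aldehyde used at once
Reagents that add atoms: none
Why: Semi-reduction of an α-alkoxy ester; the first equivalent of hydride is spent on the free hydroxyl, the chelated aluminium hemiacetal is stable at −78 °C and gives the aldehyde only on work-up, and C8 is untouched.

Step 6
Reactants: 12 (R)-3-(benzyloxy)-2-[4-(3-hydroxypropyl)-2,6-dimethoxyphenoxy]propanal; 3 1-{[1,3-bis(benzyloxy)propan-2-yl]oxy}-4-iodo-2-methoxybenzene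
Product: 13 (1S,2R)-3-(benzyloxy)-1-(4-{[1,3-bis(benzyloxy)propan-2-yl]oxy}-3-methoxyphenyl)-2-[4-(3-hydroxypropyl)-2,6-dimethoxyphenoxy]propan-1-ol
Conditions: 3 (1.5 equiv), CrCl2 (20 mol %), NiBr2(bpy) (5 mol %), Cp2ZrCl2 (1.2 equiv), Et4NOTs (0.1 M), DMF, undivided cell, Al anode, Ni-foam cathode, constant current (about 2.5 F/mol), 0 °C; aq. NH4Cl work-up
Reagents that add atoms: none
Why: Proposed new method: the cathode keeps chromium in the divalent state and nickel in the zerovalent state, zerovalent nickel inserts into the C–I bond of 3, the aryl group passes to chromium, and the weakly basic aryl–chromium species (trivalent chromium, so it should neither enolise 12 nor be quenched by its free hydroxyl) adds to the aldehyde through a polar Felkin–Anh transition state (C8–OAr bond anti to the incoming aryl, attack past the C8 hydrogen, chelation disfavoured by DMF and by the hindered, poorly donating aryloxy oxygen), so the bought (R) centre at C8 sets the new (S) centre at C7 (erythro), while Cp2ZrCl2 takes the alkoxide off chromium so that it turns over; the closest known reaction type is the electrochemical Cr/Ni-catalysed Nozaki–Hiyama–Kishi coupling of alkenyl and aryl halides with simple aldehydes, which has not been shown for an aryl iodide adding to an epimerisable α-aryloxy-β-alkoxy aldehyde under 1,2-induction.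

Step 7
Reactants: 13 (1S,2R)-3-(benzyloxy)-1-(4-{[1,3-bis(benzyloxy)propan-2-yl]oxy}-3-methoxyphenyl)-2-[4-(3-hydroxypropyl)-2,6-dimethoxyphenoxy]propan-1-ol
Product: 14 (1S,2R)-1-{4-[(1,3-dihydroxypropan-2-yl)oxy]-3-methoxyphenyl}-2-[4-(3-hydroxypropyl)-2,6-dimethoxyphenoxy]propane-1,3-diol
Conditions: H2 (1 atm), Pd/C (10 wt % Pd), EtOAc–EtOH 1:1, rt
Reagents that add atoms: none
Why: Catalytic hydrogenolysis of the three benzyl ethers under neutral conditions, where the alkyl aryl ethers and the secondary benzylic alcohol persist; no stereocentre is touched.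

## Compound list

1 | 4-iodo-2-methoxyphenol | COc1cc(I)ccc1O | starting material
2 | 1,3-bis(benzyloxy)propan-2-ol | OC(COCc1ccccc1)COCc1ccccc1 | starting material
3 | 1-{[1,3-bis(benzyloxy)propan-2-yl]oxy}-4-iodo-2-methoxybenzene | COc1cc(I)ccc1OC(COCc1ccccc1)COCc1ccccc1 | intermediate
4 | O-benzyl-L-serine, (S)-2-amino-3-(benzyloxy)propanoic acid | N[C@@H](COCc1ccccc1)C(=O)O | starting material
5 | (S)-3-(benzyloxy)-2-diazoniopropanoate (diazonium carboxylate, formed in the flask) | N#[N+][C@@H](COCc1ccccc1)C(=O)[O-] | intermediate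
6 | (R)-3-[(benzyloxy)methyl]oxiran-2-one (alpha-lactone, formed in the flask) | O1[C@H](COCc2ccccc2)C1=O | intermediate
7 | (S)-3-(benzyloxy)-2-hydroxypropanoic acid | O[C@@H](COCc1ccccc1)C(=O)O | intermediate
8 | methyl (S)-3-(benzyloxy)-2-hydroxypropanoate | O[C@@H](COCc1ccccc1)C(=O)OC | intermediate
9 | 4-(3-hydroxypropyl)-2,6-dimethoxyphenol (dihydrosinapyl alcohol) | COc1cc(CCCO)cc(OC)c1O | starting material
10 | methyl (S)-3-(benzyloxy)-2-{[(trifluoromethyl)sulfonyl]oxy}propanoate (alpha-triflate, formed in the flask) | FC(F)(F)S(=O)(=O)O[C@@H](COCc1ccccc1)C(=O)OC | intermediate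
11 | methyl (R)-3-(benzyloxy)-2-[4-(3-hydroxypropyl)-2,6-dimethoxyphenoxy]propanoate | COc1cc(CCCO)cc(OC)c1O[C@H](COCc1ccccc1)C(=O)OC | intermediate
12 | (R)-3-(benzyloxy)-2-[4-(3-hydroxypropyl)-2,6-dimethoxyphenoxy]propanal | COc1cc(CCCO)cc(OC)c1O[C@H](COCc1ccccc1)C=O | intermediate
13 | (1S,2R)-3-(benzyloxy)-1-(4-{[1,3-bis(benzyloxy)propan-2-yl]oxy}-3-methoxyphenyl)-2-[4-(3-hydroxypropyl)-2,6-dimethoxyphenoxy]propan-1-ol | COc1cc([C@H](O)[C@@H](COCc2ccccc2)Oc2c(OC)cc(CCCO)cc2OC)ccc1OC(COCc1ccccc1)COCc1ccccc1 | intermediate
14 | (1S,2R)-1-{4-[(1,3-dihydroxypropan-2-yl)oxy]-3-methoxyphenyl}-2-[4-(3-hydroxypropyl)-2,6-dimethoxyphenoxy]propane-1,3-diol (7S,8R in neolignan numbering) | COc1cc([C@H](O)[C@@H](CO)Oc2c(OC)cc(CCCO)cc2OC)ccc1OC(CO)CO | target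

## Step count and risk

Total steps: 7. Longest linear sequence: 6 (steps 2–7, from 4 to 14); step 1 is the side branch that makes 3.

Most likely to fail:

Step 6 (proposed new step). The risks are an erythro:threo ratio below the modest selectivity hoped for (the two epimers of 13 are separated by chromatography), erosion at C8 of the labile aldehyde, and aryl homocoupling. The fallback sets out from 3 and 12 and uses known chemistry. Iodine–magnesium exchange of 3 with i-PrMgCl·LiCl in THF at −20 °C gives (4-{[1,3-bis(benzyloxy)propan-2-yl]oxy}-3-methoxyphenyl)magnesium chloride F1. About 2.2 equiv of it is added to 12 in THF at −78 °C, one equivalent being spent on the free hydroxyl. This is the classical aryl-Grignard addition to an α-aryloxy aldehyde under non-chelating Felkin–Anh control; after removal of the threo epimer it comes back to the route at 13.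

Step 5. The risks are over-reduction to the primary alcohol, loss of benzyl alcohol by β-elimination, and epimerisation of 12 on handling. The fallback sets out from 11. Treatment with MeNH(OMe)·HCl and i-PrMgCl in THF at −20 °C gives the Weinreb amide (R)-3-(benzyloxy)-2-[4-(3-hydroxypropyl)-2,6-dimethoxyphenoxy]-N-methoxy-N-methylpropanamide F2. Its chelated tetrahedral adduct with LiAlH4 (THF, −40 °C) cannot be reduced further and releases the aldehyde on work-up, coming back to the route at 12.

Step 4. The risks are slow SN2 attack of the hindered 2,6-dimethoxyphenoxide on a secondary triflate and stray O-triflation of the primary alcohol of 9. The fallback sets out from 8. A Mitsunobu reaction (PPh3, DIAD, toluene, 0 °C → rt, inversion) with commercial 4-allyl-2,6-dimethoxyphenol (C=CCc1cc(OC)c(O)c(OC)c1), which has no free alcohol, gives methyl (R)-2-(4-allyl-2,6-dimethoxyphenoxy)-3-(benzyloxy)propanoate F3. Hydroboration–oxidation (9-BBN, THF, rt; then NaBO3·4H2O, H2O) converts the allyl group into the 3-hydroxypropyl chain and comes back to the route at 11.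

## Further compounds

F1 | step 6 | (4-{[1,3-bis(benzyloxy)propan-2-yl]oxy}-3-methoxyphenyl)magnesium chloride (LiCl complex) | COc1cc([Mg]Cl)ccc1OC(COCc1ccccc1)COCc1ccccc1
F2 | step 5 | (R)-3-(benzyloxy)-2-[4-(3-hydroxypropyl)-2,6-dimethoxyphenoxy]-N-methoxy-N-methylpropanamide | COc1cc(CCCO)cc(OC)c1O[C@H](COCc1ccccc1)C(=O)N(C)OC
F3 | step 4 | methyl (R)-2-(4-allyl-2,6-dimethoxyphenoxy)-3-(benzyloxy)propanoate | COc1cc(CC=C)cc(OC)c1O[C@H](COCc1ccccc1)C(=O)OC
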